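All runs are simulated for an exercise; scatter was added.

**The question.** Ask how much target the zeta flask can hold within 6.0 h, and reckon with the fraction of the rise left, not the fraction made.

| flask | substrate | catalyst | remark | time |
|---|---|---|---|---|
| zeta | 0.67 M | 1 mM | the very flask that is asked about, followed so far |  |
| alpha | 0.34 M | 1 mM | run made earlier |  |
| flask | 0.67 M | 1.0 mM |  | 6.0 h |

| run | time / h | target / % |
|---|---|---|
| zeta | 0.833 | 10.5 |
| zeta | 1.00 | 11.4 |
| zeta | 1.33 | 14.7 |
| zeta | 1.50 | 14.3 |
| zeta | 2.00 | 16.9 |
| zeta | 2.50 | 16.7 |
| alpha | 0.833 | 10.0 |
| alpha | 1.00 | 12.3 |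
| alpha | 1.33 | 14.8 |
| alpha | 1.50 | 16.1 |
| alpha | 2.00 | 18.0 |
| alpha | 2.50 | 19.2 |

(scatter of a reading: 0.5 percentage points)

1. the moment within 6.0 h at which there is most target
2. the amount of target, in percent of the substrate charged, at that time
3. earliest time at which at least nineteen twentieths of that best amount are there
4. latest time at which they still are

**The floor.** Average the last two zeta readings to get 16.8% at 2.25 h, a floor for the best in zeta, read with a scatter of 0.5 percentage points per reading.

**The ceiling.** Average the zeta readings at 1.00 h and 1.33 h to get 13.1% at about half that later time, and treat the rise as a first-order relaxation, in which each equal span gains the same fraction of what the span before it gained. The late level over the early one, less one, then gives 0.287, the fraction left, and the spans of zeta sum to 18.3%, my estimate of a ceiling for a curve that levels or falls, carrying the scatter of the readings it comes from.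

**The tightening.** Add a third span to reach 17.9% at 3.50 h; a fourth adds 0.31 points, and a single reading scatters by 0.5 points; commit for zeta to about this level and time.

**The check.** The forecast stands inside the bracket with 17.8% at 3.5 h and a window from 2.3 h to 5.3 h, expecting “a broad, shallow maximum”; the zeta flask gives 18.0% at 3.32 h, with a window from 2.20 h to 5.06 h.

    substrate + catalyst ⇌ target + catalyst, rate k1*[substrate]*[catalyst] forward; the back reaction follows from the equilibrium constant (K = 0.490, k = 110 M⁻¹ h⁻¹)
    target ⇌ isomer of the product (K = 0.410, k = 0.660 h⁻¹)
    isomer of the product + catalyst ⇌ substrate + catalyst, rate k3*[catalyst]*[isomer of the product] forward; the back reaction follows from the equilibrium constant (k = 1800 M⁻¹ h⁻¹)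
    2 substrate → homo dimer (k = 0.280 M⁻¹ h⁻¹)
    catalyst ⇌ dormant form (K = 0.360, k = 0.540 h⁻¹)

**Second use.** The best of zeta lies between floor and ceiling, and by 6.00 h its target is down to 16.3% while homo dimer holds 48.9% of the substrate charged. Now take the alpha readings at the same times: they give 13.6% and 18.6%, so a fraction left of 0.373, larger than the 0.287 of zeta, and a ceiling of 21.7%. The alpha flask, run on to 6.0 h, reaches a highest target of 21.2%.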